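**Retrosynthetic overview**
- Target 18 comes from its O8‑triethylsilyl ether 17, which arises from 15 by Barton–McCombie removal of the C12 oxygen. 15 comes from homoallylic alcohol 12 by hydroboration and acetylation, with the vinyl group converted first so that no homoallyl radical rearrangement can occur.
- Key disconnection C12–C13: reagent‑controlled (Z)‑crotylboration of aldehyde 5 with a pinene‑derived crotylborane made from cis‑2‑butene 6 and (−)‑Ipc2BOMe 7. This step sets C13.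
- Aldehyde 5 comes from (+)‑sclareolide 1 by lactone reduction, bis‑silylation, selective O12 desilylation and oxidation.
- Rings: none is formed. Rings A and B, with C5, C8, C9 and C10, are taken intact from sclareolide; only its lactone ring is opened.

Assumption: names use labdane numbering (C9 carries the chain C11–C12–C13(C16)–C14–C15; ring carbons are 5S,8R,9R,10S throughout, 8α = the sclareol‑type 8R oxygen).

**Step 1**
Reactants: 1 (+)-sclareolide
Product: 2 13,14,15,16-tetranorlabdane-8α,12-diol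
Conditions: LiAlH4, THF, 0 °C to rt; then H2O, 15% aq NaOH, H2O
Reagents that add atoms: none
Why: LiAlH4 reduction of the lactone gives the diol without touching any stereocenter, so C5, C8, C9 and C10 are carried over from sclareolide.

**Step 2**
Reactants: 2 13,14,15,16-tetranorlabdane-8α,12-diol
Product: 3 8α,12-bis(triethylsilyloxy)-13,14,15,16-tetranorlabdane
Conditions: TESOTf (2.5 equiv), 2,6-lutidine, CH2Cl2, −78 to 0 °C
Reagents that add atoms: triethylsilyl trifluoromethanesulfonate (TESOTf), CC[Si](CC)(CC)OS(=O)(=O)C(F)(F)F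
Why: Silyl triflate silylation is reactive enough to cap the hindered tertiary C8–OH as well as the primary OH, which later prevents lactol formation.

**Step 3**
Reactants: 3 8α,12-bis(triethylsilyloxy)-13,14,15,16-tetranorlabdane
Product: 4 8α-(triethylsilyloxy)-13,14,15,16-tetranorlabdan-12-ol
Conditions: PPTS (0.1 equiv), MeOH/CH2Cl2 1:1, 0 °C, TLC control
Reagents that add atoms: none
Why: Acid‑catalysed methanolysis of a primary triethylsilyl ether is far faster than that of the hindered tertiary one, so kinetic desilylation frees only O12.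

**Step 4**
Reactants: 4 8α-(triethylsilyloxy)-13,14,15,16-tetranorlabdan-12-ol
Product: 5 8α-(triethylsilyloxy)-13,14,15,16-tetranorlabdan-12-al
Conditions: Dess–Martin periodinane, CH2Cl2, 0 °C to rt
Reagents that add atoms: none
Why: Dess–Martin oxidation stops at the aldehyde, and the silylated O8 cannot close onto it to form a lactol.

**Step 5**
Reactants: 5 8α-(triethylsilyloxy)-13,14,15,16-tetranorlabdan-12-al; 6 cis-2-butene; 7 (−)-B-methoxydiisopinocampheylborane [(−)-Ipc2BOMe, the enantiomer made from (+)-α-pinene]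
Product: 12 (12R,13R)-8α-(triethylsilyloxy)labd-14-en-12-ol, via (Z)-crotylpotassium 8 (not isolated), via potassium crotyl(methoxy)diisopinocampheylborate 9 (not isolated), via (Z)-crotyldiisopinocampheylborane 10 (not isolated), via diisopinocampheylborinate ester 11 (not isolated)
Conditions: 6, KOtBu, n-BuLi, THF, −78 to −45 °C; 7, −78 °C; BF3·OEt2, −78 °C; 5, −78 °C, 4 h; then 3 M NaOH, 30% H2O2, rt
Reagents that add atoms: KOtBu, CC(C)(C)[O-].[K+] (supplies only the potassium of intermediates 8 and 9; 12 contains nothing but the atoms of 5 and 6 plus hydrogen)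
Why: Brown asymmetric crotylboration (a carbonyl allylation) joins C12 to C13 through a closed chair transition state in which the Z geometry gives the 12,13‑syn relationship and the isopinocampheyl groups from (+)-α-pinene choose the aldehyde face, setting C12 as R and C13 as R.

**Step 6**
Reactants: 12 (12R,13R)-8α-(triethylsilyloxy)labd-14-en-12-ol
Product: 14 (12R,13R)-8α-(triethylsilyloxy)labdane-12,15-diol, via bis(9-BBN) adduct 13 (not isolated)
Conditions: 9-BBN (3 equiv), THF, 0 °C to rt; then 3 M NaOH, 30% H2O2, 0 °C to rt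
Reagents that add atoms: 9-BBN, C1CC2CCCC(C1)B2 (boron and bicyclic unit only in intermediate 13); hydrogen peroxide, OO (the C15 hydroxyl oxygen of 14)
Why: Hydroboration–oxidation with bulky 9-BBN places boron only on the terminal carbon of the monosubstituted alkene and oxidation gives the primary alcohol, leaving C13 untouched.

**Step 7**
Reactants: 14 (12R,13R)-8α-(triethylsilyloxy)labdane-12,15-diol
Product: 15 (12R,13R)-12-hydroxy-8α-(triethylsilyloxy)labdan-15-yl acetate
Conditions: AcCl (1.1 equiv), 2,4,6-collidine, CH2Cl2, −78 °C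
Reagents that add atoms: acetyl chloride, CC(=O)Cl
Why: In this selective acylation the unhindered primary C15–OH reacts at −78 °C much faster than the hindered secondary C12–OH flanked by the C13 branch and the decalin.

**Step 8**
Reactants: 15 (12R,13R)-12-hydroxy-8α-(triethylsilyloxy)labdan-15-yl acetate
Product: 16 (12R,13R)-12-(imidazol-1-ylthiocarbonyloxy)-8α-(triethylsilyloxy)labdan-15-yl acetate
Conditions: 1,1'-thiocarbonyldiimidazole (3 equiv), DMAP (0.3 equiv), toluene, 90 °C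
Reagents that add atoms: 1,1'-thiocarbonyldiimidazole, S=C(n1ccnc1)n1ccnc1
Why: Thioacylation of the only free hydroxyl (first half of a Barton–McCombie deoxygenation) runs under near‑neutral conditions that spare the acetate and the silyl ether.

**Step 9**
Reactants: 16 (12R,13R)-12-(imidazol-1-ylthiocarbonyloxy)-8α-(triethylsilyloxy)labdan-15-yl acetate
Product: 17 (13S)-8α-(triethylsilyloxy)labdan-15-yl acetate
Conditions: Bu3SnH (2.5 equiv), AIBN (0.2 equiv), toluene, 110 °C
Reagents that add atoms: none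
Why: In the Barton–McCombie radical deoxygenation the stannyl radical adds to C=S, the C12–O bond fragments and the secondary radical takes H from Bu3SnH, so C12 becomes CH2 while C13 is untouched (its descriptor changes to S only because the priorities change).

**Step 10**
Reactants: 17 (13S)-8α-(triethylsilyloxy)labdan-15-yl acetate
Product: 18 (13S)-8α-hydroxylabdan-15-yl acetate (target, CNP0188939.1)
Conditions: HF·pyridine, pyridine, THF, 0 °C to rt
Reagents that add atoms: none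
Why: Fluoride‑mediated desilylation, driven by the strong Si–F bond, cleaves the tertiary silyl ether under buffered conditions that neither hydrolyse the acetate nor dehydrate the tertiary alcohol.

**Compound list**
1 | (+)-sclareolide, (3aR,5aS,9aS,9bR)-3a,6,6,9a-tetramethyldecahydronaphtho[2,1-b]furan-2(1H)-one | O=C1C[C@@H]2[C@@]3(C)CCCC(C)(C)[C@@H]3CC[C@@]2(C)O1 | starting material
2 | 13,14,15,16-tetranorlabdane-8α,12-diol, (1R,2R,4aS,8aS)-1-(2-hydroxyethyl)-2,5,5,8a-tetramethyldecahydronaphthalen-2-ol | OCC[C@@H]1[C@@]2(C)CCCC(C)(C)[C@@H]2CC[C@@]1(C)O | intermediate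
3 | 8α,12-bis(triethylsilyloxy)-13,14,15,16-tetranorlabdane | CC[Si](CC)(CC)OCC[C@@H]1[C@@]2(C)CCCC(C)(C)[C@@H]2CC[C@@]1(C)O[Si](CC)(CC)CC | intermediate
4 | 8α-(triethylsilyloxy)-13,14,15,16-tetranorlabdan-12-ol | OCC[C@@H]1[C@@]2(C)CCCC(C)(C)[C@@H]2CC[C@@]1(C)O[Si](CC)(CC)CC | intermediate
5 | 8α-(triethylsilyloxy)-13,14,15,16-tetranorlabdan-12-al | O=CC[C@@H]1[C@@]2(C)CCCC(C)(C)[C@@H]2CC[C@@]1(C)O[Si](CC)(CC)CC | intermediate
6 | cis-2-butene, (Z)-but-2-ene | C/C=C\C | starting material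
7 | (−)-B-methoxydiisopinocampheylborane, both isopinocampheyl groups from (+)-α-pinene | COB([C@@H]1C[C@@H]2C[C@H]([C@H]1C)C2(C)C)[C@@H]1C[C@@H]2C[C@H]([C@H]1C)C2(C)C | starting material
8 | (Z)-crotylpotassium, potassium (Z)-but-2-en-1-ide (C4H7K) | C/C=C\[CH2-].[K+] | intermediate
9 | potassium (Z)-but-2-enyl(methoxy)diisopinocampheylborate, K[Ipc2B(OMe)(crotyl)] | C/C=C\C[B-](OC)([C@@H]1C[C@@H]2C[C@H]([C@H]1C)C2(C)C)[C@@H]1C[C@@H]2C[C@H]([C@H]1C)C2(C)C.[K+] | intermediate
10 | (Z)-but-2-enyldiisopinocampheylborane, (Z)-crotyl-B(Ipc)2 | C/C=C\CB([C@@H]1C[C@@H]2C[C@H]([C@H]1C)C2(C)C)[C@@H]1C[C@@H]2C[C@H]([C@H]1C)C2(C)C | intermediate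
11 | (12R,13R)-12-(diisopinocampheylboryloxy)-8α-(triethylsilyloxy)labd-14-ene (borinate ester of 12) | C=C[C@@H](C)[C@H](OB([C@@H]3C[C@@H]4C[C@H]([C@H]3C)C4(C)C)[C@@H]3C[C@@H]4C[C@H]([C@H]3C)C4(C)C)C[C@@H]1[C@@]2(C)CCCC(C)(C)[C@@H]2CC[C@@]1(C)O[Si](CC)(CC)CC | intermediate
12 | (12R,13R)-8α-(triethylsilyloxy)labd-14-en-12-ol (12,13-syn) | C=C[C@@H](C)[C@H](O)C[C@@H]1[C@@]2(C)CCCC(C)(C)[C@@H]2CC[C@@]1(C)O[Si](CC)(CC)CC | intermediate
13 | (12R,13R)-15-(9-borabicyclo[3.3.1]non-9-yl)-12-(9-borabicyclo[3.3.1]non-9-yloxy)-8α-(triethylsilyloxy)labdane | C1CCC2CCCC1B2CC[C@@H](C)[C@H](OB1C2CCCC1CCC2)C[C@@H]1[C@@]2(C)CCCC(C)(C)[C@@H]2CC[C@@]1(C)O[Si](CC)(CC)CC | intermediate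
14 | (12R,13R)-8α-(triethylsilyloxy)labdane-12,15-diol | OCC[C@@H](C)[C@H](O)C[C@@H]1[C@@]2(C)CCCC(C)(C)[C@@H]2CC[C@@]1(C)O[Si](CC)(CC)CC | intermediate
15 | (12R,13R)-12-hydroxy-8α-(triethylsilyloxy)labdan-15-yl acetate | CC(=O)OCC[C@@H](C)[C@H](O)C[C@@H]1[C@@]2(C)CCCC(C)(C)[C@@H]2CC[C@@]1(C)O[Si](CC)(CC)CC | intermediate
16 | (12R,13R)-12-(imidazol-1-ylthiocarbonyloxy)-8α-(triethylsilyloxy)labdan-15-yl acetate | CC(=O)OCC[C@@H](C)[C@H](OC(=S)n1ccnc1)C[C@@H]1[C@@]2(C)CCCC(C)(C)[C@@H]2CC[C@@]1(C)O[Si](CC)(CC)CC | intermediate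
17 | (13S)-8α-(triethylsilyloxy)labdan-15-yl acetate | CC(=O)OCC[C@@H](C)CC[C@@H]1[C@@]2(C)CCCC(C)(C)[C@@H]2CC[C@@]1(C)O[Si](CC)(CC)CC | intermediate
18 | (5S,8R,9R,10S,13S)-8-hydroxylabdan-15-yl acetate | CC(=O)OCC[C@@H](C)CC[C@@H]1[C@@]2(C)CCCC(C)(C)[C@@H]2CC[C@@]1(C)O | target

**Totals**
Total step count: 10. Longest linear sequence: 10 steps (1 to 18).

**Steps most likely to fail, each with a fallback**

Step 3 (selective O12 desilylation). Over‑ or under‑cleavage would give diol 2 or returned 3. The fallback sets out from 2 and comes back at 4, replacing kinetic discrimination by orthogonal protection. Ac2O/pyridine at 0 °C acetylates only the primary alcohol to give 8α-hydroxy-13,14,15,16-tetranorlabdan-12-yl acetate F1. TESOTf/2,6-lutidine then silylates O8 to give 8α-(triethylsilyloxy)-13,14,15,16-tetranorlabdan-12-yl acetate F2. K2CO3 in MeOH removes the acetate and returns 4.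

Step 5 (crotylboration). The Z‑crotylborane must be generated and kept cold, and the aldehyde sits next to a crowded decalin, so conversion or selectivity at C13 may be poor. The fallback sets out from 5 and comes back at 12, building the same two stereocenters by an auxiliary‑controlled aldol followed by methylenation.
- An Evans syn‑aldol of 5 with the boron enolate of (S)-4-benzyl-3-propionyloxazolidin-2-one (Bu2BOTf, i-Pr2NEt, CH2Cl2, −78 to 0 °C) gives (4S)-4-benzyl-3-[(12R,13S)-12-hydroxy-8α-(triethylsilyloxy)-15-norlabdan-14-oyl]oxazolidin-2-one F3.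
- MeONHMe·HCl/AlMe3 converts it into the Weinreb amide (12R,13S)-12-hydroxy-N-methoxy-N-methyl-8α-(triethylsilyloxy)-15-norlabdan-14-amide F4.
- TMSCl/imidazole gives the silyl ether (12R,13S)-N-methoxy-N-methyl-8α-(triethylsilyloxy)-12-(trimethylsilyloxy)-15-norlabdan-14-amide F5.
- i-Bu2AlH at −78 °C gives the aldehyde (12R,13S)-8α-(triethylsilyloxy)-12-(trimethylsilyloxy)-15-norlabdan-14-al F6.
- Wittig methylenation (Ph3PCH3Br, KN(SiMe3)2, THF) gives (12R,13R)-8α-(triethylsilyloxy)-12-(trimethylsilyloxy)labd-14-ene F7.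
- K2CO3 in MeOH removes only the trimethylsilyl group and returns 12.

Step 8 (thioacylation of the hindered C12 alcohol, on which the radical step depends). If the alcohol resists thioacylation or the radical reduction is poor, the fallback sets out from 14 and comes back at 18, using ionic hydride displacement and a final selective acetylation.
- TBSCl/imidazole silylates the primary alcohol to give (12R,13R)-15-(tert-butyldimethylsilyloxy)-8α-(triethylsilyloxy)labdan-12-ol F8.
- MsCl/Et3N gives the mesylate (12R,13R)-15-(tert-butyldimethylsilyloxy)-8α-(triethylsilyloxy)labdan-12-yl methanesulfonate F9.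
- LiEt3BH in THF (0 °C to reflux) displaces the mesylate by hydride to give (13S)-15-(tert-butyldimethylsilyloxy)-8α-(triethylsilyloxy)labdane F10; elimination is the risk here.
- HF·pyridine removes both silyl groups to give (13S)-labdane-8α,15-diol F11.
- Ac2O/pyridine at 0 °C acetylates only the primary alcohol and gives 18.

**Further compounds**
F1 | step 3 | 8α-hydroxy-13,14,15,16-tetranorlabdan-12-yl acetate | CC(=O)OCC[C@@H]1[C@@]2(C)CCCC(C)(C)[C@@H]2CC[C@@]1(C)O
F2 | step 3 | 8α-(triethylsilyloxy)-13,14,15,16-tetranorlabdan-12-yl acetate | CC(=O)OCC[C@@H]1[C@@]2(C)CCCC(C)(C)[C@@H]2CC[C@@]1(C)O[Si](CC)(CC)CC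
F3 | step 5 | (4S)-4-benzyl-3-[(12R,13S)-12-hydroxy-8α-(triethylsilyloxy)-15-norlabdan-14-oyl]oxazolidin-2-one | O=C1OC[C@H](Cc2ccccc2)N1C(=O)[C@@H](C)[C@H](O)C[C@@H]1[C@@]2(C)CCCC(C)(C)[C@@H]2CC[C@@]1(C)O[Si](CC)(CC)CC
F4 | step 5 | (12R,13S)-12-hydroxy-N-methoxy-N-methyl-8α-(triethylsilyloxy)-15-norlabdan-14-amide | CON(C)C(=O)[C@@H](C)[C@H](O)C[C@@H]1[C@@]2(C)CCCC(C)(C)[C@@H]2CC[C@@]1(C)O[Si](CC)(CC)CC
F5 | step 5 | (12R,13S)-N-methoxy-N-methyl-8α-(triethylsilyloxy)-12-(trimethylsilyloxy)-15-norlabdan-14-amide | CON(C)C(=O)[C@@H](C)[C@H](O[Si](C)(C)C)C[C@@H]1[C@@]2(C)CCCC(C)(C)[C@@H]2CC[C@@]1(C)O[Si](CC)(CC)CC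
F6 | step 5 | (12R,13S)-8α-(triethylsilyloxy)-12-(trimethylsilyloxy)-15-norlabdan-14-al | O=C[C@@H](C)[C@H](O[Si](C)(C)C)C[C@@H]1[C@@]2(C)CCCC(C)(C)[C@@H]2CC[C@@]1(C)O[Si](CC)(CC)CC
F7 | step 5 | (12R,13R)-8α-(triethylsilyloxy)-12-(trimethylsilyloxy)labd-14-ene | C=C[C@@H](C)[C@H](O[Si](C)(C)C)C[C@@H]1[C@@]2(C)CCCC(C)(C)[C@@H]2CC[C@@]1(C)O[Si](CC)(CC)CC
F8 | step 8 | (12R,13R)-15-(tert-butyldimethylsilyloxy)-8α-(triethylsilyloxy)labdan-12-ol | CC(C)(C)[Si](C)(C)OCC[C@@H](C)[C@H](O)C[C@@H]1[C@@]2(C)CCCC(C)(C)[C@@H]2CC[C@@]1(C)O[Si](CC)(CC)CC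
F9 | step 8 | (12R,13R)-15-(tert-butyldimethylsilyloxy)-8α-(triethylsilyloxy)labdan-12-yl methanesulfonate | CC(C)(C)[Si](C)(C)OCC[C@@H](C)[C@H](OS(C)(=O)=O)C[C@@H]1[C@@]2(C)CCCC(C)(C)[C@@H]2CC[C@@]1(C)O[Si](CC)(CC)CC
F10 | step 8 | (13S)-15-(tert-butyldimethylsilyloxy)-8α-(triethylsilyloxy)labdane | CC(C)(C)[Si](C)(C)OCC[C@@H](C)CC[C@@H]1[C@@]2(C)CCCC(C)(C)[C@@H]2CC[C@@]1(C)O[Si](CC)(CC)CC
F11 | step 8 | (13S)-labdane-8α,15-diol | OCC[C@@H](C)CC[C@@H]1[C@@]2(C)CCCC(C)(C)[C@@H]2CC[C@@]1(C)O
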